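**Retrosynthetic overview**
1. The C3 benzoyl group and the C2 O-methyl group come off first. Ring A (C1–C2–C3–C4–C5–C9) is then opened at C1–C2 and C4–C5 (Effenberger α,α′-annulation with malonyl dichloride), which leaves ring B (C1–C8–C7–C6–C5–C9) as a cyclohexanone silyl enol ether.
2. Enabling feature: in ring B the C9 carbonyl carbon is 1,5-related, along both arcs (C9–C1–C8–C7 and C9–C5–C6–C7), to the allylic CH2 of the C7 prenyl group. Once that CH2 is raised to C=O, C8 with its two methyl groups, C7 and the whole prenyl chain together are the symmetric dienone phorone.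
3. Key disconnection: a formal [4+2] across C6–C7 and C8–C1 between phorone (C7=C8) and the acyclic 2-silyloxydiene C6H2=C5(lavandulyl)–C9(OSi)=C1H(prenyl).
4. The diene comes from an α-methylene ketone (β-keto phosphonate alkylation, then olefination with formaldehyde) and (S)-lavandulyl iodide, which is made by auxiliary-controlled deconjugative prenylation.
5. Order of ring formation: ring B in the key step, then ring A.

Key step: step 9

Remark: C1–C9 are the bicyclo[3.3.1]nonane positions of the target: C1 bridgehead with prenyl, C2 OMe, C3 benzoyl, C4 C=O, C5 bridgehead with lavandulyl, C6 CH2, C7 CH-prenyl, C8 CMe2, C9 bridging C=O. These numbers are used for the same atoms in all intermediates. Lavandulyl means 5-methyl-2-(prop-1-en-2-yl)hex-4-en-1-yl. Its stereocentre keeps the spatial arrangement of (S)-lavandulol throughout, and the descriptor becomes R once the CH2 group carries carbon. The trione is drawn as its triketo tautomer.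

Step 1
Reactants: 1 (S)-4-benzyl-1,3-oxazolidin-2-one; 2 3-methylbut-2-enoyl chloride
Product: 3 (S)-4-benzyl-3-(3-methylbut-2-enoyl)-1,3-oxazolidin-2-one
Conditions: n-BuLi, THF, −78 °C; then 2, −78 to 0 °C
Reagents that add atoms: none
Why: N-acylation of the lithiated oxazolidinone with an acid chloride is the standard entry to chiral imides and touches no stereocentre.

Step 2
Reactants: 3 imide; 4 prenyl bromide (1-bromo-3-methylbut-2-ene)
Product: 5 (S)-4-benzyl-3-[(2S)-5-methyl-2-(prop-1-en-2-yl)hex-4-enoyl]-1,3-oxazolidin-2-one
Conditions: NaHMDS, THF, −78 °C; then 4, −78 to −30 °C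
Reagents that add atoms: none
Why: Deconjugative α-alkylation of an α,β-unsaturated N-acyloxazolidinone: γ-deprotonation gives the sodium-chelated Z-dienolate, which takes up the prenyl group at the α-carbon on the face opposite the benzyl group and so sets the side-chain stereocentre as 2S.

Step 3
Reactants: 5 alkylated imide
Product: 6 (S)-lavandulol, (2S)-5-methyl-2-(prop-1-en-2-yl)hex-4-en-1-ol
Conditions: LiBH4, H2O (1 equiv), Et2O, 0 °C
Reagents that add atoms: none
Why: Reductive removal of the auxiliary by hydride attack on the exocyclic imide carbonyl is faster than enolisation, so the stereocentre is kept and the auxiliary is recovered.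

Step 4
Reactants: 6 (S)-lavandulol
Product: 7 (S)-lavandulyl iodide, (3S)-3-(iodomethyl)-2,6-dimethylhepta-1,5-diene
Conditions: I2, PPh3, imidazole, CH2Cl2, 0 °C
Reagents that add atoms: iodine, II
Why: Appel-type iodination is an SN2 displacement at the primary carbon under neutral conditions, so the adjacent stereocentre and both alkenes are left alone.

Step 5
Reactants: 8 dimethyl (2-oxopropyl)phosphonate; 4 prenyl bromide
Product: 9 dimethyl (6-methyl-2-oxohept-5-en-1-yl)phosphonate
Conditions: NaH, THF, 0 °C; n-BuLi, 0 °C; then 4
Reagents that add atoms: none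
Why: γ-Alkylation of a β-keto phosphonate dianion, in which the more basic terminal carbanion reacts selectively with the allylic bromide.

Step 6
Reactants: 9 β-keto phosphonate; 7 (S)-lavandulyl iodide
Product: 10 dimethyl {1-[(2R)-lavandulyl]-6-methyl-2-oxohept-5-en-1-yl}phosphonate (both epimers at the P-bearing carbon)
Conditions: NaH, THF–DMPU, 0 to 60 °C
Reagents that add atoms: none
Why: SN2 C-alkylation of the soft sodium β-keto phosphonate anion with a primary iodide; the new P-bearing stereocentre forms as a mixture that the next step erases.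

Step 7
Reactants: 10 alkylated β-keto phosphonate
Product: 11 2-[(2R)-lavandulyl]-7-methylocta-1,6-dien-3-one (α-methylene ketone, C6H2=C5–C9=O)
Conditions: 37% aq. HCHO, K2CO3, THF–H2O, rt
Reagents that add atoms: formaldehyde, C=O
Why: Horner–Wadsworth–Emmons olefination with formaldehyde turns the phosphonate carbon regiospecifically into the C5=C6 methylene unit, which direct methylenation of a ketone with two similar α-CH2 groups could not do.

Step 8
Reactants: 11 α-methylene ketone
Product: 12 (3Z)-3-(tert-butyldimethylsilyloxy)-2-[(2R)-lavandulyl]-7-methylocta-1,3,6-triene (2-silyloxydiene C6=C5–C9(OTBS)=C1)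
Conditions: TBSOTf, Et3N, CH2Cl2, 0 °C
Reagents that add atoms: tert-butyldimethylsilyl triflate, CC(C)(C)[Si](C)(C)OS(=O)(=O)C(F)(F)F
Why: Soft enolisation and silylation of a vinyl ketone, in which only the α′-CH2 (C1) can be deprotonated and the amine/silyl triflate conditions give the Z-enol ether that places the prenyl group outside the s-cis diene.

Step 9
Reactants: 12 2-silyloxydiene; 13 phorone (2,6-dimethylhepta-2,5-dien-4-one)
Product: 14 ring-B cyclohexene, C9(OTBS)=C5(lavandulyl), C6H2, C7H(CO–CH=CMe2), C8Me2, C1H(prenyl), with C1 prenyl and C7 acyl cis, (1R,7R)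
Conditions: 3,3-diphenyl-1-(2-methylphenyl)tetrahydro-1H,3H-pyrrolo[1,2-c][1,3,2]oxazaborole (20 mol %, enantiomer chosen to give (1R,7R)-14), AlBr3 (16 mol %), 13 (3 equiv), CH2Cl2, −40 °C
Reagents that add atoms: none
Why: Proposed new method: the AlBr3-activated oxazaborolidine binds the carbonyl oxygen of 13 and starts a strongly asynchronous normal-demand [4+2] cycloaddition, in which the enol-ether carbon C1 of 12 attacks the β,β-dimethyl carbon C8 (Mukaiyama–Michael phase) and the developing enolate carbon C7 closes onto the methylene terminus C6, so that the silyl group stays on O9 and the product is the regiodefined C5=C9 silyl enol ether. The closest known reaction types are the Diels–Alder reaction of hindered 2-silyloxydienes with β,β-disubstituted enones under mixed AlBr3/AlMe3 catalysis and the enantioselective Diels–Alder reaction of 2-silyloxydienes with less substituted acyclic enones under cationic oxazaborolidine catalysis, and only their combination on a β,β-dimethyl enone is new. Ring B, the only ring closed, forms in a suprafacial [4π+2π] mode from the s-cis diene (in the stepwise limit a 6-endo-trig Michael closure of C7 onto C6). C7 is controlled by the catalyst, whose aryl groups should cover one face of the bound enone arm (carbonyl on boron, α-C–H in contact with the ring oxygen) and, in the chosen enantiomer, leave the Re face at C7 open, while C1 follows from the endo rule and the Z-enol ether, which place the C1 prenyl and C7 acyl groups cis and diequatorial; C8 is not stereogenic and the lavandulyl centre is a spectator. The step needs regioselectivity, secured by the 2-silyloxy group that makes C1 the nucleophilic terminus and pairs it with the electrophilic β-carbon C8, and chemoselectivity, secured because the isolated alkenes of 12 are far weaker nucleophiles than the silyl dienol ether, both arms of 13 are equivalent, and the α′-branched enone left in 14 is much more hindered than the excess 13. The cis C1 substituent also anchors C7 thermodynamically until the neighbouring carbonyl group is removed.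

Step 10
Reactants: 14 enone adduct
Product: 15 allylic alcohol, C7–CH(OH)–CH=CMe2 (both carbinol epimers), otherwise as 14
Conditions: DIBAL-H, CH2Cl2, −78 °C
Reagents that add atoms: none
Why: 1,2-Reduction of the hindered enone at low temperature leaves the silyl enol ether and the alkenes alone and removes the acidity of H7; the carbinol configuration is irrelevant.

Step 11
Reactants: 15 allylic alcohol
Product: 16 allylic methyl carbonate, C7–CH(OCO2Me)–CH=CMe2, otherwise as 14
Conditions: ClCO2Me, pyridine, 4-(dimethylamino)pyridine (10 mol %), CH2Cl2, 0 °C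
Reagents that add atoms: methyl chloroformate, COC(=O)Cl
Why: Acylation of the secondary allylic alcohol installs the leaving group needed for π-allyl formation without touching any stereocentre of the ring.

Step 12
Reactants: 16 allylic carbonate
Product: 17 ring-B silyl enol ether, C9(OTBS)=C5(lavandulyl), C7H(prenyl), C8Me2, C1H(prenyl), (1R,7R)
Conditions: Pd(PPh3)4 (5 mol %), LiBHEt3, THF, rt
Reagents that add atoms: none
Why: Tsuji–Trost-type hydrogenolysis, in which zerovalent palladium ionises the carbonate to a 1,1-dimethyl-π-allyl complex and the borohydride delivers hydride to the less substituted terminus (the carbon on C7), which gives the trisubstituted prenyl alkene and leaves C7 untouched.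

Step 13
Reactants: 17 ring-B silyl enol ether; 18 malonyl dichloride
Product: 20 (1R,5S,7R)-5-[(2R)-lavandulyl]-8,8-dimethyl-1,7-diprenylbicyclo[3.3.1]nonane-2,4,9-trione, via keto acid chloride 19 (not isolated)
Conditions: 18, CH2Cl2, −20 °C to rt; then KOH, benzyltriethylammonium chloride (10 mol %), H2O, rt
Reagents that add atoms: none
Why: Effenberger cyclisation of a 2,6-disubstituted cyclohexanone silyl enol ether, in which C5 is acylated axially on the ring face that carries only the axial H7 (anti to the equatorial C7 prenyl group) and the tethered acid chloride can reach the C1 enol only on that same face, so C7 sets both C5 and C1 while ring A closes as a 1,3-diaxial six-membered bridge.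

Step 14
Reactants: 20 trione
Product: 21 (1R,5S,7R)-2-methoxy-5-[(2R)-lavandulyl]-8,8-dimethyl-1,7-diprenylbicyclo[3.3.1]non-2-ene-4,9-dione
Conditions: Me2SO4, K2CO3, acetone, rt
Reagents that add atoms: dimethyl sulfate, COS(=O)(=O)OC
Why: O-alkylation of the vinylogous acid enolate should favour O2, which is flanked by the slim prenyl CH2, over O4, which is screened by the β-branched lavandulyl chain; the regioisomeric ether is separated and returned to 20 by LiOH hydrolysis.

Step 15
Reactants: 21 methyl enol ether; 22 benzoyl chloride
Product: 23 target, (1R,5R,7R)-3-benzoyl-2-methoxy-8,8-dimethyl-1,7-bis(3-methylbut-2-enyl)-5-[(2R)-5-methyl-2-(prop-1-en-2-yl)hex-4-enyl]bicyclo[3.3.1]non-2-ene-4,9-dione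
Conditions: LiTMP, THF, −78 °C; then 22
Reagents that add atoms: none
Why: Vinylic α-lithiation of the β-methoxy enone at C3, the only acidic site now that both bridgeheads are quaternary, followed by C-acylation is the established way to place the C3 acyl group on such enol ethers and changes no stereocentre.

**Compound list**
1 | (S)-4-benzyl-1,3-oxazolidin-2-one | O=C1N[C@@H](Cc2ccccc2)CO1 | starting material
2 | 3-methylbut-2-enoyl chloride | CC(C)=CC(=O)Cl | starting material
3 | (S)-4-benzyl-3-(3-methylbut-2-enoyl)-1,3-oxazolidin-2-one | CC(C)=CC(=O)N1[C@@H](Cc2ccccc2)COC1=O | intermediate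
4 | prenyl bromide | CC(C)=CCBr | starting material
5 | α-prenylated β,γ-unsaturated imide (2S) | C=C(C)[C@H](CC=C(C)C)C(=O)N1[C@@H](Cc2ccccc2)COC1=O | intermediate
6 | (S)-lavandulol | C=C(C)[C@H](CC=C(C)C)CO | intermediate
7 | (S)-lavandulyl iodide | C=C(C)[C@H](CC=C(C)C)CI | intermediate
8 | dimethyl (2-oxopropyl)phosphonate | CC(=O)CP(=O)(OC)OC | starting material
9 | dimethyl (6-methyl-2-oxohept-5-en-1-yl)phosphonate | CC(C)=CCCC(=O)CP(=O)(OC)OC | intermediate
10 | α-lavandulyl β-keto phosphonate (epimers at the P-bearing carbon) | C=C(C)[C@H](CC=C(C)C)CC(C(=O)CCC=C(C)C)P(=O)(OC)OC | intermediate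
11 | 2-[(2R)-lavandulyl]-7-methylocta-1,6-dien-3-one | C=C(C)[C@H](CC=C(C)C)CC(=C)C(=O)CCC=C(C)C | intermediate
12 | (3Z)-2-silyloxydiene | C=C(C)[C@H](CC=C(C)C)CC(=C)/C(O[Si](C)(C)C(C)(C)C)=C/CC=C(C)C | intermediate
13 | phorone | CC(C)=CC(=O)C=C(C)C | starting material
14 | ring-B adduct with C7 3-methylbut-2-enoyl group (1R,7R) | C=C(C)[C@H](CC=C(C)C)CC1=C(O[Si](C)(C)C(C)(C)C)[C@H](CC=C(C)C)C(C)(C)[C@H](C(=O)C=C(C)C)C1 | intermediate
15 | allylic alcohol (carbinol epimers) | C=C(C)[C@H](CC=C(C)C)CC1=C(O[Si](C)(C)C(C)(C)C)[C@H](CC=C(C)C)C(C)(C)[C@H](C(O)C=C(C)C)C1 | intermediate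
16 | allylic methyl carbonate | C=C(C)[C@H](CC=C(C)C)CC1=C(O[Si](C)(C)C(C)(C)C)[C@H](CC=C(C)C)C(C)(C)[C@H](C(OC(=O)OC)C=C(C)C)C1 | intermediate
17 | ring-B silyl enol ether with all three side chains (1R,7R) | C=C(C)[C@H](CC=C(C)C)CC1=C(O[Si](C)(C)C(C)(C)C)[C@H](CC=C(C)C)C(C)(C)[C@H](CC=C(C)C)C1 | intermediate
18 | malonyl dichloride | O=C(Cl)CC(=O)Cl | starting material
19 | keto acid chloride, C5-acylated ring-B ketone (not isolated) | C=C(C)[C@H](CC=C(C)C)C[C@@]1(C(=O)CC(=O)Cl)C[C@@H](CC=C(C)C)C(C)(C)[C@@H](CC=C(C)C)C1=O | intermediate
20 | bicyclo[3.3.1]nonane-2,4,9-trione (1R,5S,7R) | C=C(C)[C@H](CC=C(C)C)C[C@@]12C[C@@H](CC=C(C)C)C(C)(C)[C@@](CC=C(C)C)(C1=O)C(=O)CC2=O | intermediate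
21 | C2 methyl enol ether (1R,5S,7R) | C=C(C)[C@H](CC=C(C)C)C[C@@]12C[C@@H](CC=C(C)C)C(C)(C)[C@@](CC=C(C)C)(C1=O)C(OC)=CC2=O | intermediate
22 | benzoyl chloride | O=C(Cl)c1ccccc1 | starting material
23 | CNP0385193.1 | C=C(C)[C@H](CC=C(C)C)C[C@@]12C[C@@H](CC=C(C)C)C(C)(C)[C@@](CC=C(C)C)(C1=O)C(OC)=C(C(=O)c1ccccc1)C2=O | target

**Totals**
Total step count: 15.
Longest linear sequence: 14 (steps 1–4 and 6–15).

**Steps most likely to fail**

Step 9. The bulky chiral Lewis acid may not turn over with two hindered partners, the diene may be protodesilylated, or facial discrimination at C7 may be poor.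
- The fallback sets out from 12 and 13 and splits the event into its two known halves.
- A TiCl4-promoted Mukaiyama–Michael addition at −78 °C, known for β,β-dimethyl enones, should give after aqueous work-up the acyclic enedione F1.
- DBU in THF then closes ring B by intramolecular Michael addition of C7 onto C6 to give the all-cis ring-B diketone F2.
- All three ring stereocentres of F2 lie α to a carbonyl group. The two ring diastereomers, which differ only in their sense relative to the lavandulyl centre, can therefore be separated by chromatography and the unwanted one re-equilibrated with DBU.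
- Silylation with TBSOTf/Et3N toward the less hindered C5 comes back to the route at 14.

Step 13. O-acylation to an enol lactone, failure of the closure at the hindered C1, or attack of the liberated HCl on the isopropenyl and prenyl alkenes may dominate.
- The fallback sets out from 17 and builds ring A in two separate events.
- C-acylation with methyl 3-chloro-3-oxopropanoate in CH2Cl2 in the presence of 2,6-di-tert-butylpyridine gives the C5-acylated β-keto ester F3.
- A Dieckmann condensation with KOt-Bu in THF follows, in which the C1 enolate attacks the ester. It is driven by formation of the stabilised β-diketone enolate and comes back to the route at 20.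

Step 14. Methylation may go mainly to the wrong oxygen (O4).
- The fallback sets out from 20 and turns this bias to advantage.
- The more accessible oxygen is capped with the much bulkier TIPSOTf/2,6-lutidine to give the C4 triisopropylsilyl enol ether F4.
- MeOTf with 2,6-di-tert-butyl-4-methylpyridine then alkylates the remaining vinylogous-ester carbonyl oxygen O2.
- Loss of the silyl group from the resulting dialkoxyallyl cation on CsF work-up comes back to the route at 21.

**Further compounds**
F1 | step 9 | acyclic enedione, C6H2=C5(lavandulyl)–C9(=O)–C1H(prenyl)–C8Me2–C7H2–CO–CH=CMe2 (epimers at C1) | C=C(C)[C@H](CC=C(C)C)CC(=C)C(=O)C(CC=C(C)C)C(C)(C)CC(=O)C=C(C)C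
F2 | step 9 | all-cis ring-B diketone, 2-lavandulyl-5,5-dimethyl-4-(3-methylbut-2-enoyl)-6-prenylcyclohexanone | C=C(C)[C@H](CC=C(C)C)C[C@H]1C[C@@H](C(=O)C=C(C)C)C(C)(C)[C@@H](CC=C(C)C)C1=O
F3 | step 13 | C5-acylated β-keto ester, methyl 3-oxo-3-(ring-B ketone C5-yl)propanoate | C=C(C)[C@H](CC=C(C)C)C[C@@]1(C(=O)CC(=O)OC)C[C@@H](CC=C(C)C)C(C)(C)[C@@H](CC=C(C)C)C1=O
F4 | step 14 | C4 triisopropylsilyl enol ether of the trione | C=C(C)[C@H](CC=C(C)C)C[C@@]12C[C@@H](CC=C(C)C)C(C)(C)[C@@](CC=C(C)C)(C1=O)C(=O)C=C2O[Si](C(C)C)(C(C)C)C(C)C
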